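The numbers in the tables come from a simulation with made-up constants, noise included.

6.00 min into the grey run the target already stands at 7.4% of the starting material charged, and I want the whole curve for a leaner flask.

| flask | starting material | partner | remark | time |
|---|---|---|---|---|
| grey | 1.8 M | 2.4 M | run made earlier |  |
| flask | 1.2 M | 2.40 M |  | 1.5 h |

grey run (percent of the starting material charged)

| time / min | target / % |
|---|---|
| 6.00 | 7.4 |
| 12.0 | 11.7 |
| 20.0 | 13.1 |
| 30.0 | 12.7 |
| 50.0 | 11.2 |

(each reading ± 0.3 percentage points)

- a species is counted by the starting material in it: one side product B counts as two
- steps thought possible: starting material + partner -> target; starting material -> side product A; 2 starting material -> side product B; target <-> isomer of the product; target -> over-reaction product; partner -> decomposed reagent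

- the best time, 1.5 h at the latest, for target
- the amount of target, in percent of the starting material charged, at that time
- earliest time at which at least nineteen twentieths of that best amount are there
- latest time at which they still are

If the step to target is first order in each reactant, target counted in percent of the charge opens at a pace k·c(partner), and c(starting material) cancels: a pseudo-first-order rate. The flask holds 2.40 M of partner, as the grey run did, so I carry the grey opening pace over. The first reading gives the chord 0.0123 min⁻¹. Dividing the highest grey reading, 13.1% at 20.0 min, by that chord gives a production time of 10.7 min, the time the peak would take at opening pace.

In the flask, the first-order loss keeps its opening pace per unit of starting material, while the route to side product B opens, per unit, at 0.667 of its grey pace. One run can't split the two, so I guess equal shares. Production time then stretches by 1.20, and I commit to 15.7% near 24.0 min.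

The weak link is the chord, taken across a curve that is already bending. The first two readings together remove that bend and give 0.0149 min⁻¹, a reading with its scatter: this is the opening slope σ, the fraction of the charge becoming target per minute at the start, and the chord lies below it. Production time shortens to 8.79 min, but my figure stands, since σ enters the product and leaves it again.

The forecast gives 14.2% at 0.4 h, with a window from 0.24 h to 0.63 h, lower than my figure, and expects “a slightly higher, slightly later peak”.

The flask gives 14.4% at 0.447 h, with its window from 0.302 h to 0.658 h, 1.3 percentage points below my figure.

    starting material + partner → target (k = 1.20 × 10⁻⁴ M⁻¹ s⁻¹)
    starting material → side product A (k = 1.60 × 10⁻⁴ s⁻¹)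
    2 starting material → side product B (k = 9.50 × 10⁻⁵ M⁻¹ s⁻¹)
    target ⇌ isomer of the product (K = 2.10, k = 5.20 × 10⁻⁴ s⁻¹)
    target → over-reaction product (k = 1.10 × 10⁻⁴ s⁻¹)
    partner → decomposed reagent (k = 2.40 × 10⁻⁴ s⁻¹)

At 0.448 h the flask still holds 42.7% of its starting material and 58.4% of its partner. Its production time by σ is 9.66 min. The neighbouring flask with 0.96 M of partner opens, by the same rule, at 0.00597 min⁻¹, which over that production time makes 5.77%; its simulated best is 6.35%.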